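The data come from a simulation for substances that don't exist, noise included.

At 20 min we want the J in the violet flask, and then what each option adds to it.

- violet: X 0.050 M; Z 0.60 equiv; Q 1.2 equiv; temperature 40 °C; the very flask that is asked about, followed so far
- flask: X 0.050 M; Z 0.600 equiv; Q 1.20 equiv; temperature 40 °C; time 20 min

violet run (percent of the X charged)

| time / min | J / % | X / % |
|---|---|---|
| 1.50 | 18.9 | 81.6 |
| 4.00 | 35.3 | 62.2 |
| 8.00 | 46.0 | 48.5 |
| 12.0 | 48.5 | 42.6 |

(scatter of a reading: 1 percentage point)

* J, in percent of the X first charged, at 20 min
* which option adds most J ("none" when 2 percentage points or less is all one gets) (zeta / eta / theta / gamma / none)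
* J present, with what was taken out counted in, in percent of the X first charged, after zeta
* J present, with what was taken out counted in, in percent of the X first charged, after eta

- zeta: change nothing and wait 10 min more
- eta: at 20 min take out 90 % of the J then present, then wait 10 min
- theta: at 20 min raise the temperature by 20 K, then wait 10 min
- gamma: at 20 min add Q, 100 % of the amount charged, then wait 10 min

- removed J is counted in
- the earlier runs do not show what temperature does; that part of a forecast is a guess
- additions bring no volume worth counting

We assume that one Z turns one X into J. The quantity we carry is then the Z ceiling, the percent of the charged X that the charged Z can turn into J: 60.0 %. This lies below the charged X, which makes Z the limiting reagent.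

J starts steeply, with 18.9 % by 1.50 min. A straight line through that reading meets the ceiling at 4.76 min, and we take that as our estimate of the knee of the curve. The reading at 4.00 min, 35.3 %, already lies below the line.

We take the rate as a constant times X times Z, both as fractions of the X charged. Mean amounts over the first stretch then give a constant of 0.275 min⁻¹. At the late end X moves slowly, so with X at 42.6 % the remaining Z has a half-life of about 5.91 min.

To join the two ends, we let the last rise of J, 2.5 percentage points between 8.00 min and 12.0 min, fade at that pace. Each such interval then brings 0.626 of the one before. This assumes that any leak of J fades with it, and it is our weakest step. Our reckoning puts the level of the curve at 52.7 %, which is 7.3 points under the ceiling.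

Our reckoning gives 51.0 % at 20 min and 52.2 % after zeta. That gain of 1.2 points is within the margin. The other options lie beyond this reckoning.

The forecast stands lower than ours, with 47 % at 20 min, 41 % after zeta, 48.5 % after eta and none as the best option, and it argues that "Heat speeds the loss, and Q does not relieve the lack of Z".

The violet flask gives 51.8 % at 20 min, 52.0 % after zeta and 55.1 % after eta. The best option is theta, which adds 5.8 points.

    X + Z → J (k = 0.0950 M⁻¹ s⁻¹, Ea = 44.0 kJ mol⁻¹)
    X + Q → L (k = 0.00210 M⁻¹ s⁻¹, Ea = 81.0 kJ mol⁻¹)
    J ⇌ E (K = 0.190, k = 1.40 × 10⁻⁴ s⁻¹, Ea = 103 kJ mol⁻¹, ΔH = −73.0 kJ mol⁻¹)
    (constants at 40 °C)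

In the violet flask at 20.0 min the step from X and Z to J has a half-life of 6.8 min for Z and 75 min for X. Z then stands at 5.4 % of its charge, which is 3.2 points of the 60.0 % ceiling still unspent, beside 35.8 % of X. A neighbouring flask, the same but with 2.40 equiv of Z, has its ceiling at 240 %, above the charged X. At 20.0 min that flask holds 88.9 % of J, with 59 % of its Z left and 0.016 % of its X.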